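At early times the violet, grey and blue runs look alike in L: at 3.00 h it reads 28.7%, 28.4% and 28.5% of the charge, although E differs from run to run. J comes with a lag, so what leaves L first waits in an unread pool. By 4.00 h, J reads 11.5%, 10.1% and 6.7% from lowest E to highest, a spread of 4.8 percentage points against a scatter of 0.5 points.

| flask | L | Z | E | remark | time |
|---|---|---|---|---|---|
| violet | 0.20 M | 0.24 M (fed, over 40 min) | 0.086 M | run made earlier |  |
| grey | 0.20 M | 0.24 M (fed, over 40 min) | 0.31 M | run made earlier |  |
| blue | 0.20 M | 0.24 M (fed, over 40 min) | 0.94 M | run made earlier |  |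
| north-west | 0.20 M | 0.240 M (fed, over 40 min) | 0.100 M |  | 8.0 h |
| north-east | 0.20 M | 0.240 M (fed, over 40 min) | 0.300 M |  | 8.0 h |
| south-west | 0.20 M | 0.240 M (fed, over 40 min) | 1.00 M |  | 8.0 h |

| run | time / h | J / % | L / % |
|---|---|---|---|
| violet | 0.333 | 0.5 | 87.2 |
| violet | 1.00 | 0 | 66.3 |
| violet | 2.00 | 3.2 | 42.6 |
| violet | 3.00 | 5.8 | 28.7 |
| violet | 4.00 | 11.5 | 19.0 |
| grey | 0.833 | 0 | 70.1 |
| grey | 1.50 | 1.9 | 53.2 |
| grey | 2.50 | 3.5 | 34.9 |
| grey | 3.00 | 5.9 | 28.4 |
| grey | 4.00 | 10.1 | 18.5 |
| blue | 0.833 | 0.4 | 70.1 |
| blue | 1.50 | 0.8 | 53.1 |
| blue | 2.50 | 3.4 | 35.1 |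
| blue | 3.00 | 3.7 | 28.5 |
| blue | 4.00 | 6.7 | 19.2 |

(readings scatter by 0.5 percentage points)

- the earlier runs were read with a standard deviation of 0.5 percentage points
- "hardly changes" means that all values lie within two and a half points (for a concentration: within two and a half percent of the largest)

* amount of J at the end, in percent of the L charged for north-west, north-east, south-west, in this order
* the course of these numbers from the first flask to the last (falls, then rises / falls all the way / hardly changes / rises all the way / rises, then falls)

The forecast holds that “E inhibits the second step” and drains the pool by a consecutive first-order expression. It gives 26.9%, 23.4% and 15.9%, a row that falls all the way. Its north-west value, set over the violet reading at 4.00 h, is a stretch of 2.34.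

I hold another view. The pool may need a partner made from Z, charged at 1.20 per L, and E may compete for that Z. My working assumption is that a partner building up offsets the drain of the pool, so that J grows in step with pool-time, the running integral of the fraction that has left L.

The violet L reading gives a first-order constant of 0.415 h⁻¹. Pool-time is then the elapsed time minus the fraction of L gone divided by that constant: 2.05 h at 4.00 h and 5.68 h at 8.0 h. Their ratio, 2.77, I call the stretch factor: J at 8.0 h per J at 4.00 h in one flask, as long as J keeps step with pool-time.

The asked flasks hold E at 0.100 M, 0.300 M and 1.00 M against 0.086 M, 0.31 M and 0.94 M in the runs, so I carry the readings over unchanged and get 31.9%, 28.0% and 18.6%. For north-west this is higher than the forecast, though the direction of the row is the same.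

The simulation gives 34.2%, 28.2% and 16.2%, a row that falls all the way.

    L → Q (k = 0.00700 min⁻¹)
    Z → X (k = 0.00450 min⁻¹)
    Q + X → J (k = 0.0120 M⁻¹ min⁻¹)
    Z + E → D (k = 0.0130 M⁻¹ min⁻¹)

In north-west, while Z falls from 29.7% of its charge at 4.00 h to 8.29% at 8.00 h, Q + X → J runs with X at 47.2% and then 46.3% of the Z charge at these two times, close to pseudo-first-order in Q, and J stretches from 11.5% to 34.2%, a factor of 2.97 against the carried 2.77. South-west is the flask where the forecast stands nearest the simulation: Z is down to 3.12% at 4.00 h and 0.0801% at 8.00 h, X sinks from 21.1% to 14.0% of the Z charge, and J stretches by 2.46, against 2.77 carried and 2.37 for the forecast's value over the blue reading.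

(The earlier runs and the new flask stem from a simulated flask with made-up constants, and the scatter is random.)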